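**Retrosynthetic overview**
- Target 9 is cut at C2–H (hydride to an oxocarbenium ion) and at C3–C4 (closure of ring C). Both bonds form in one operation from the acyclic, achiral aryl 1-arylvinyl ether 5, whose future C4 is a CH2OMe group.
- 5 comes from aryl ester 4 by carbonyl methylenation (C2=C3). 4 comes from aldehyde ester 3 by reductive etherification (C4 to the benzylic ether level). 3 comes from salicylaldehyde 1 and acid chloride 2 (O1–C2 bond).
- Enabling feature: C4 is benzylic on ring A, ortho to O1 and para to the C7 methoxy group, so it ionises easily. C2 sits between O1 and ring B, so C2=C3 is an enol ether that is nucleophilic at C3 and leaves a stabilised cation at C2. The six atoms C4, C4a, C8a, O1, C2, C3 form one conjugated array that closes at its ends.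
- Rings A and B are bought. Ring C is the only ring made, and it is made last, together with the only stereocentre.

Key step: step 4

Assumption: flavan numbering (O1, C2, C3, C4, C4a, C5 to C8, C8a; ring B C1' to C6') is used for all intermediates, and the (R)-acid of step 4 is assumed to expose the Re face of C2; if a test run shows the opposite sense, the (S)-acid is used.

Step 1
Reactants: 1 2-hydroxy-3,4-dimethoxybenzaldehyde; 2 3,4,5-trimethoxybenzoyl chloride
Product: 3 6-formyl-2,3-dimethoxyphenyl 3,4,5-trimethoxybenzoate
Conditions: Et3N (1.5 equiv), 4-(dimethylamino)pyridine (5 mol%), CH2Cl2, 0 °C to rt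
Reagents that add atoms: none
Why: O-acylation of a phenol by an acid chloride under nucleophilic catalysis (Schotten–Baumann-type esterification) should go cleanly because the aldehyde is inert here and the acylpyridinium ion overrides the internal hydrogen bond of the salicylaldehyde; no stereocentre is formed.

Step 2
Reactants: 3 6-formyl-2,3-dimethoxyphenyl 3,4,5-trimethoxybenzoate
Product: 4 2,3-dimethoxy-6-(methoxymethyl)phenyl 3,4,5-trimethoxybenzoate
Conditions: Et3SiH (1.1 equiv), Me3SiOMe (1.5 equiv), FeCl3 (5 mol%), MeNO2, 0 °C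
Reagents that add atoms: methoxytrimethylsilane, CO[Si](C)(C)C
Why: Lewis-acid-catalysed reductive etherification of an aromatic aldehyde with a silane and an alkoxysilane runs without any free alkoxide, so the aroyl group cannot migrate from the phenol oxygen to the benzylic oxygen; no stereocentre is formed.

Step 3
Reactants: 4 2,3-dimethoxy-6-(methoxymethyl)phenyl 3,4,5-trimethoxybenzoate
Product: 5 5-(1-{[2,3-dimethoxy-6-(methoxymethyl)phenyl]oxy}ethenyl)-1,2,3-trimethoxybenzene
Conditions: Cp2TiMe2 (2.5 equiv), toluene, 70 °C, dark; filtration through basic alumina (hexane/EtOAc, 1% Et3N)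
Reagents that add atoms: dimethyltitanocene Cp2TiMe2, [CH3-].[CH3-].[Ti+4].[cH-]1cccc1.[cH-]1cccc1
Why: Petasis methylenation, a carbonyl olefination in which Cp2Ti=CH2 formed thermally from Cp2TiMe2 turns the ester C=O into C=CH2, is standard for aryl benzoates and leaves aryl and benzylic methyl ethers untouched; no stereocentre is formed.

Step 4
Reactants: 5 5-(1-{[2,3-dimethoxy-6-(methoxymethyl)phenyl]oxy}ethenyl)-1,2,3-trimethoxybenzene
Product: 9 (2S)-7,8,3',4',5'-pentamethoxyflavan, via benzylic cation 6 (not isolated), via oxocarbenium ion 7 (not isolated), via 4H-chromene 8 (not isolated)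
Conditions: (R)-N-[4-oxido-2,6-bis(2,4,6-triisopropylphenyl)dinaphtho[2,1-d:1',2'-f][1,3,2]dioxaphosphepin-4-yl]-1,1,1-trifluoromethanesulfonamide (10 mol%), 5 Å molecular sieves, toluene (0.02 M), argon, 0 °C to rt until 5 is consumed; then diethyl 2,6-dimethyl-1,4-dihydropyridine-3,5-dicarboxylate (1.3 equiv), 0 °C to rt; Et3N quench
Reagents that add atoms: none
Why: Proposed new method: the chiral acid protonates the benzylic ether oxygen of 5 and methanol leaves to give cation 6, whose charge is shared by O1 and the C7 methoxy group, the enol ether terminus C3 then bonds to C4 so that the charge moves to C2 in oxocarbenium ion 7, and 7 rests as 4H-chromene 8 by reversible loss of a C3 proton until the dihydropyridine is added and hands a hydride to C2 of re-formed 7. The closest known reaction types are the acid-catalysed alkylation of enol ethers by electron-rich benzylic alcohols and ethers and the chiral-phosphate-directed transfer hydrogenation of 1-benzopyrylium and cyclic iminium ions with dihydropyridines, and what is new is their merger into one reductive ring closure on an aryl 1-arylvinyl ether. Ring C closes in the 6-endo-trig mode with respect to C2=C3, which can equally be read as a cationic 6π electrocyclisation of the array C4, C4a, C8a, O1, C2, C3 that gives ring A its aromaticity back. The only stereocentre, C2, is set by the catalyst: its anion is ion-paired with planar 7 and hydrogen-bonded to the N–H of the dihydropyridine, and this ternary assembly should deliver hydride to the Re face of C2, which gives (S). The step needs attack on C4 through C3 and not through C2 or C2' of ring B, which the substrate secures because only bonding at C3 places the charge on the carbon held by O1 and ring B, whereas bonding at C2 would leave a primary cation and bonding at C2' a seven-membered ring. It also needs hydride to reach 7 only, which is secured by adding the reductant after 5 is consumed, so that neither 6 nor C-protonated 5 is present to be reduced, while high dilution and the sieves (uptake of methanol) hold back intermolecular benzylation and alcoholysis of the enol ether.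

**Compound list**
1 | 2-hydroxy-3,4-dimethoxybenzaldehyde | O=Cc1ccc(OC)c(OC)c1O | starting material
2 | 3,4,5-trimethoxybenzoyl chloride | COc1cc(C(=O)Cl)cc(OC)c1OC | starting material
3 | 6-formyl-2,3-dimethoxyphenyl 3,4,5-trimethoxybenzoate | COc1cc(C(=O)Oc2c(C=O)ccc(OC)c2OC)cc(OC)c1OC | intermediate
4 | 2,3-dimethoxy-6-(methoxymethyl)phenyl 3,4,5-trimethoxybenzoate | COCc1ccc(OC)c(OC)c1OC(=O)c1cc(OC)c(OC)c(OC)c1 | intermediate
5 | 5-(1-{[2,3-dimethoxy-6-(methoxymethyl)phenyl]oxy}ethenyl)-1,2,3-trimethoxybenzene | C=C(Oc1c(COC)ccc(OC)c1OC)c1cc(OC)c(OC)c(OC)c1 | intermediate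
6 | 3,4-dimethoxy-2-{[1-(3,4,5-trimethoxyphenyl)ethenyl]oxy}benzyl cation (paired with the catalyst anion) | C=C(Oc1c([CH2+])ccc(OC)c1OC)c1cc(OC)c(OC)c(OC)c1 | intermediate
7 | 7,8-dimethoxy-2-(3,4,5-trimethoxyphenyl)-3,4-dihydrochromenylium (paired with the catalyst anion) | COc1cc(C2=[O+]c3c(OC)c(OC)ccc3CC2)cc(OC)c1OC | intermediate
8 | 7,8-dimethoxy-2-(3,4,5-trimethoxyphenyl)-4H-chromene | COc1cc(C2=CCc3ccc(OC)c(OC)c3O2)cc(OC)c1OC | intermediate
9 | (2S)-7,8,3',4',5'-pentamethoxyflavan | COc1cc([C@@H]2CCc3ccc(OC)c(OC)c3O2)cc(OC)c1OC | target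

Total step count: 4. Longest linear sequence: 4 (1, 3, 4, 5, 9).

**Steps most likely to fail**

**Step 4.**
- Acid-induced disproportionation of the resting chromene may tie the acid up as a flavylium salt before closure is complete.
- The liberated methanol may cleave the enol ether.
- The hydride transfer may show poor facial selectivity, because the cation offers the anion no hydrogen bond.

The fallback uses known chemistry only, sets out from 1 and comes back at 9. Wittig methylenation of 1 (MePPh3Br, KOtBu, 2.2 equiv each, THF) should give 2,3-dimethoxy-6-vinylphenol F1. Commercial (E)-3,4,5-trimethoxycinnamyl alcohol and methyl chloroformate (pyridine, CH2Cl2) should give (E)-3-(3,4,5-trimethoxyphenyl)allyl methyl carbonate F2. Asymmetric allylic etherification of the lithium phenoxide of F1 with F2 uses [Ir(cod)Cl]2 and a BINOL-derived phosphoramidite that bears a bis(1-phenylethyl)amino group, in THF, with the ligand antipode chosen for (S). It should give the branched ether (S)-1-ethenyl-3,4-dimethoxy-2-{[1-(3,4,5-trimethoxyphenyl)prop-2-en-1-yl]oxy}benzene F3, in which C2 is already set. Ring-closing metathesis (second-generation Grubbs catalyst RuCl2(=CHPh)(PCy3)(H2IMes), CH2Cl2, 40 °C) joins C3 and C4 as an alkene and should give (2S)-7,8-dimethoxy-2-(3,4,5-trimethoxyphenyl)-2H-chromene F4. Hydrogenation (H2, RhCl(PPh3)3, benzene/EtOH) should then give 9 without touching the C2–O1 bond.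

**Step 3.** Methylenation of the doubly ortho-substituted aryl ester may be slow, and the enol ether may hydrolyse during isolation.

The fallback sets out from 1 and comes back at 5. It makes O1–C2 by etherification and C2=C3 by elimination.
- Commercial 2-bromo-1-(3,4,5-trimethoxyphenyl)ethanone is reduced (NaBH4, MeOH, 0 °C) to racemic 2-bromo-1-(3,4,5-trimethoxyphenyl)ethan-1-ol F5.
- Mitsunobu etherification of 1 with F5 (PPh3, diisopropyl azodicarboxylate, THF) should give racemic 2-[2-bromo-1-(3,4,5-trimethoxyphenyl)ethoxy]-3,4-dimethoxybenzaldehyde F6.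
- Dehydrobromination (KOtBu, THF, 0 °C) should give 3,4-dimethoxy-2-{[1-(3,4,5-trimethoxyphenyl)ethenyl]oxy}benzaldehyde F7.
- NaBH4 in MeOH should give (3,4-dimethoxy-2-{[1-(3,4,5-trimethoxyphenyl)ethenyl]oxy}phenyl)methanol F8.
- O-methylation (NaH, MeI, THF) should give 5.

**Step 2.** The new benzylic ether may be over-reduced to a methyl group. The neighbouring aroyl carbonyl may also take part at the activated benzylic carbon.

The fallback sets out from 1 and comes back at 4. It installs the benzylic ether before the aroyl group, so that silane and Lewis acid never meet the ester.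
- Reduction of 1 (NaBH4, MeOH, 0 °C) should give 6-(hydroxymethyl)-2,3-dimethoxyphenol F9.
- Solvolysis in methanol (pyridinium p-toluenesulfonate, 5 mol%, 40 °C) should give 2,3-dimethoxy-6-(methoxymethyl)phenol F10.
- Acylation with 2 (Et3N, 4-(dimethylamino)pyridine, CH2Cl2) should give 4.

Further compounds
F1 | step 4 | 2,3-dimethoxy-6-vinylphenol | C=Cc1ccc(OC)c(OC)c1O
F2 | step 4 | (E)-3-(3,4,5-trimethoxyphenyl)allyl methyl carbonate | COC(=O)OC/C=C/c1cc(OC)c(OC)c(OC)c1
F3 | step 4 | (S)-1-ethenyl-3,4-dimethoxy-2-{[1-(3,4,5-trimethoxyphenyl)prop-2-en-1-yl]oxy}benzene | COc1cc([C@@H](Oc2c(C=C)ccc(OC)c2OC)C=C)cc(OC)c1OC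
F4 | step 4 | (2S)-7,8-dimethoxy-2-(3,4,5-trimethoxyphenyl)-2H-chromene | COc1cc([C@@H]2C=Cc3ccc(OC)c(OC)c3O2)cc(OC)c1OC
F5 | step 3 | 2-bromo-1-(3,4,5-trimethoxyphenyl)ethan-1-ol (racemic) | OC(CBr)c1cc(OC)c(OC)c(OC)c1
F6 | step 3 | 2-[2-bromo-1-(3,4,5-trimethoxyphenyl)ethoxy]-3,4-dimethoxybenzaldehyde (racemic) | O=Cc1ccc(OC)c(OC)c1OC(CBr)c1cc(OC)c(OC)c(OC)c1
F7 | step 3 | 3,4-dimethoxy-2-{[1-(3,4,5-trimethoxyphenyl)ethenyl]oxy}benzaldehyde | C=C(Oc1c(C=O)ccc(OC)c1OC)c1cc(OC)c(OC)c(OC)c1
F8 | step 3 | (3,4-dimethoxy-2-{[1-(3,4,5-trimethoxyphenyl)ethenyl]oxy}phenyl)methanol | C=C(Oc1c(CO)ccc(OC)c1OC)c1cc(OC)c(OC)c(OC)c1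
F9 | step 2 | 6-(hydroxymethyl)-2,3-dimethoxyphenol | OCc1ccc(OC)c(OC)c1O
F10 | step 2 | 2,3-dimethoxy-6-(methoxymethyl)phenol | COCc1ccc(OC)c(OC)c1O
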